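**Retrosynthetic overview**
1. Target 15 is an unsymmetrical biquinone. The last step is a Teuber oxidation of the resorcinol ring (ring B, methoxyphenethyl half) of quinone–resorcinol 14.
2. The central C–C bond of 14 comes from an intermolecular Michael addition of resorcinol 12 (C-nucleophile) to the only free β-carbon of hydroxyquinone 9 (ring A, phenethyl half), with re-oxidation in the same flask.
3. 9 comes from resorcinol 8 by Teuber oxidation. 8 and 12 come from stilbenes 7 and 11 by one-pot hydrogenation/debenzylation.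
4. 7 and 11 come from one common phosphonate 5 by Horner–Wadsworth–Emmons olefination with benzaldehyde or 2-methoxybenzaldehyde. 5 is made from 3,5-dihydroxy-4-methylbenzoic acid.
5. No ring is built: both six-membered carbocycles come from the benzoic acid. Ring A is raised to the quinone first (step 7), ring B last (step 11).

Assumption: the SMILES carries no stereodescriptor (no stereocentre, biquinone axis unspecified), so the compound is made as drawn and no asymmetric step is needed.

**Route**

Step 1
Reactants: 1 3,5-dihydroxy-4-methylbenzoic acid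
Product: 2 benzyl 3,5-bis(benzyloxy)-4-methylbenzoate
Conditions: BnBr (3.3 equiv), K2CO3, DMF, 60 °C
Reagents that add atoms: benzyl bromide, BrCc1ccccc1
Why: Williamson etherification and carboxylate O-alkylation (SN2) mask both phenols and the acid in one operation with groups that a later hydrogenolysis removes.

Step 2
Reactants: 2 benzyl 3,5-bis(benzyloxy)-4-methylbenzoate
Product: 3 [3,5-bis(benzyloxy)-4-methylphenyl]methanol
Conditions: LiAlH4, THF, 0 °C to rt
Reagents that add atoms: none
Why: Hydride reduction of the ester gives the primary benzylic alcohol while the benzyl aryl ethers are inert.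

Step 3
Reactants: 3 [3,5-bis(benzyloxy)-4-methylphenyl]methanol
Product: 4 1,3-bis(benzyloxy)-5-(bromomethyl)-2-methylbenzene
Conditions: PBr3 (0.4 equiv), CH2Cl2, 0 °C
Reagents that add atoms: phosphorus tribromide, BrP(Br)Br
Why: The benzylic alcohol is converted to the bromide by SN2 displacement of its phosphite ester, a standard transformation for benzyloxy-substituted benzyl alcohols.

Step 4
Reactants: 4 1,3-bis(benzyloxy)-5-(bromomethyl)-2-methylbenzene
Product: 5 diethyl {[3,5-bis(benzyloxy)-4-methylphenyl]methyl}phosphonate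
Conditions: P(OEt)3 (neat), 140 °C
Reagents that add atoms: triethyl phosphite, CCOP(OCC)OCC
Why: The Michaelis–Arbuzov reaction of a reactive benzylic bromide is clean and is driven by loss of volatile bromoethane.

Step 5
Reactants: 5 diethyl {[3,5-bis(benzyloxy)-4-methylphenyl]methyl}phosphonate; 6 benzaldehyde
Product: 7 1,3-bis(benzyloxy)-2-methyl-5-[(E)-2-phenylethenyl]benzene
Conditions: KOC(CH3)3, THF, 0 °C to rt
Reagents that add atoms: none
Why: Horner–Wadsworth–Emmons olefination of a benzylic phosphonate with an aromatic aldehyde reliably gives the (E)-stilbene, and the alkene geometry is erased in the next step.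

Step 6
Reactants: 7 1,3-bis(benzyloxy)-2-methyl-5-[(E)-2-phenylethenyl]benzene
Product: 8 2-methyl-5-(2-phenylethyl)benzene-1,3-diol
Conditions: H2 (1 atm), 10% Pd/C, EtOAc/MeOH, rt
Reagents that add atoms: none
Why: Catalytic hydrogenation saturates the stilbene and hydrogenolyses both benzyl ethers in one pot to give the bibenzyl resorcinol.

Step 7
Reactants: 8 2-methyl-5-(2-phenylethyl)benzene-1,3-diol
Product: 9 3-hydroxy-2-methyl-5-(2-phenylethyl)cyclohexa-2,5-diene-1,4-dione
Conditions: (KSO3)2NO (2.5 equiv), KH2PO4 buffer, H2O/acetone, 0 °C to rt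
Reagents that add atoms: potassium nitrosodisulfonate (KSO3)2NO, [O]N(S(=O)(=O)[O-])S(=O)(=O)[O-].[K+].[K+]
Why: In this Teuber oxidation the only free ring positions (C4 and C6, equivalent by symmetry, each para to one OH) are oxygenated, so a single hydroxy-para-quinone results with C2 blocked by methyl.

Step 8
Reactants: 5 diethyl {[3,5-bis(benzyloxy)-4-methylphenyl]methyl}phosphonate; 10 2-methoxybenzaldehyde
Product: 11 1,3-bis(benzyloxy)-5-[(E)-2-(2-methoxyphenyl)ethenyl]-2-methylbenzene
Conditions: KOC(CH3)3, THF, 0 °C to rt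
Reagents that add atoms: none
Why: The same Horner–Wadsworth–Emmons olefination works with the ortho-methoxy aldehyde, and the geometry is again irrelevant.

Step 9
Reactants: 11 1,3-bis(benzyloxy)-5-[(E)-2-(2-methoxyphenyl)ethenyl]-2-methylbenzene
Product: 12 5-[2-(2-methoxyphenyl)ethyl]-2-methylbenzene-1,3-diol
Conditions: H2 (1 atm), 10% Pd/C, EtOAc/MeOH, rt
Reagents that add atoms: none
Why: Hydrogenation with hydrogenolysis frees the two resorcinol hydroxyls while the aryl methyl ether, which the target keeps, is untouched.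

Step 10
Reactants: 9 3-hydroxy-2-methyl-5-(2-phenylethyl)cyclohexa-2,5-diene-1,4-dione; 12 5-[2-(2-methoxyphenyl)ethyl]-2-methylbenzene-1,3-diol (1.5 equiv)
Product: 14 2-{2,4-dihydroxy-6-[2-(2-methoxyphenyl)ethyl]-3-methylphenyl}-5-hydroxy-6-methyl-3-(2-phenylethyl)cyclohexa-2,5-diene-1,4-dione, via biphenylpentol Michael adduct 13 (not isolated)
Conditions: CF3CO2H (0.3 equiv), (CF3)2CHOH, O2 (1 atm), 25 °C
Reagents that add atoms: none
Why: In this acid-promoted intermolecular Michael addition (conjugate arylation) the resorcinol attacks through C4, which is ortho to one OH and para to the other, at the only unsubstituted enone β-carbon of the acid-activated quinone; the adduct enolises to 13, O2 returns it to the quinone level, and excess 12 suppresses double arylation (no stereocentre is formed).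

Step 11
Reactants: 14 2-{2,4-dihydroxy-6-[2-(2-methoxyphenyl)ethyl]-3-methylphenyl}-5-hydroxy-6-methyl-3-(2-phenylethyl)cyclohexa-2,5-diene-1,4-dione
Product: 15 4,4'-dihydroxy-2-[2-(2-methoxyphenyl)ethyl]-5,5'-dimethyl-2'-(2-phenylethyl)-[1,1'-bi(cyclohexane)]-1,1',4,4'-tetraene-3,3',6,6'-tetrone (target)
Conditions: (KSO3)2NO (3 equiv), KH2PO4 buffer, H2O/acetone, 0 °C to rt
Reagents that add atoms: potassium nitrosodisulfonate (KSO3)2NO, [O]N(S(=O)(=O)[O-])S(=O)(=O)[O-].[K+].[K+]
Why: A second Teuber oxidation oxygenates the single remaining aromatic C–H of the resorcinol ring (para to one OH, ortho to the other), giving the second hydroxyquinone with the required substitution pattern, while the existing quinone and the anisole ring are inert to the nitroxyl radical.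

**Compound list**
1 | 3,5-dihydroxy-4-methylbenzoic acid | Cc1c(O)cc(C(=O)O)cc1O | starting material
2 | benzyl 3,5-bis(benzyloxy)-4-methylbenzoate | Cc1c(OCc2ccccc2)cc(C(=O)OCc2ccccc2)cc1OCc1ccccc1 | intermediate
3 | [3,5-bis(benzyloxy)-4-methylphenyl]methanol | Cc1c(OCc2ccccc2)cc(CO)cc1OCc1ccccc1 | intermediate
4 | 1,3-bis(benzyloxy)-5-(bromomethyl)-2-methylbenzene | Cc1c(OCc2ccccc2)cc(CBr)cc1OCc1ccccc1 | intermediate
5 | diethyl {[3,5-bis(benzyloxy)-4-methylphenyl]methyl}phosphonate | CCOP(=O)(OCC)Cc1cc(OCc2ccccc2)c(C)c(OCc2ccccc2)c1 | intermediate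
6 | benzaldehyde | O=Cc1ccccc1 | starting material
7 | 1,3-bis(benzyloxy)-2-methyl-5-[(E)-2-phenylethenyl]benzene | Cc1c(OCc2ccccc2)cc(/C=C/c2ccccc2)cc1OCc1ccccc1 | intermediate
8 | 2-methyl-5-(2-phenylethyl)benzene-1,3-diol | Cc1c(O)cc(CCc2ccccc2)cc1O | intermediate
9 | 3-hydroxy-2-methyl-5-(2-phenylethyl)cyclohexa-2,5-diene-1,4-dione | CC1=C(O)C(=O)C(CCc2ccccc2)=CC1=O | intermediate
10 | 2-methoxybenzaldehyde | COc1ccccc1C=O | starting material
11 | 1,3-bis(benzyloxy)-5-[(E)-2-(2-methoxyphenyl)ethenyl]-2-methylbenzene | COc1ccccc1/C=C/c1cc(OCc2ccccc2)c(C)c(OCc2ccccc2)c1 | intermediate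
12 | 5-[2-(2-methoxyphenyl)ethyl]-2-methylbenzene-1,3-diol | COc1ccccc1CCc1cc(O)c(C)c(O)c1 | intermediate
13 | 6'-[2-(2-methoxyphenyl)ethyl]-3,3'-dimethyl-6-(2-phenylethyl)-[1,1'-biphenyl]-2,2',4,4',5-pentol | Cc1c(O)c(O)c(CCc2ccccc2)c(-c2c(O)c(C)c(O)cc2CCc2ccccc2OC)c1O | intermediate
14 | 2-{2,4-dihydroxy-6-[2-(2-methoxyphenyl)ethyl]-3-methylphenyl}-5-hydroxy-6-methyl-3-(2-phenylethyl)cyclohexa-2,5-diene-1,4-dione | CC1=C(O)C(=O)C(CCc2ccccc2)=C(c2c(O)c(C)c(O)cc2CCc2ccccc2OC)C1=O | intermediate
15 | 4,4'-dihydroxy-2-[2-(2-methoxyphenyl)ethyl]-5,5'-dimethyl-2'-(2-phenylethyl)-[1,1'-bi(cyclohexane)]-1,1',4,4'-tetraene-3,3',6,6'-tetrone | COc1ccccc1CCC1=C(C2=C(CCc3ccccc3)C(=O)C(O)=C(C)C2=O)C(=O)C(C)=C(O)C1=O | target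

**Totals**
Total steps: 11. Longest linear sequence: 9 steps (steps 1–7, 10, 11).

**Steps most likely to fail, with fallbacks**

Step 10 (Michael arylation forming a tetra-ortho-substituted biaryl bond). The risks are a slow reaction at a hindered acceptor carbon, incomplete re-oxidation, and double arylation of 12. The fallback sets out from compound 9 and comes back to the route at compound 14. Compound 9 is brominated at its only vinylic C–H (Br2, NaOAc, AcOH, rt; addition then dehydrobromination) to give 2-bromo-5-hydroxy-6-methyl-3-(2-phenylethyl)cyclohexa-2,5-diene-1,4-dione F1. F1 is then treated with resorcinol 12 (NaOAc, EtOH, 40 °C) in a conjugate addition–elimination. Bromide leaves from the adduct, so the quinone level is kept without any oxidant, the acceptor is more electrophilic, and 14 is obtained directly.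

Step 11 (Teuber oxidation next to a bulky biaryl axis). The risks are sluggish radical coupling at the flanked position and reversible attack of the ortho phenol on the neighbouring quinone. The fallback sets out from compound 14 and comes back at compound 15. Nitrosation with NaNO2 in AcOH/EtOH at 0 °C puts a small electrophile on the free ring position and gives 2-{2,4-dihydroxy-6-[2-(2-methoxyphenyl)ethyl]-3-methyl-5-nitrosophenyl}-5-hydroxy-6-methyl-3-(2-phenylethyl)cyclohexa-2,5-diene-1,4-dione F2. Reduction with Na2S2O4 in aqueous EtOH converts the nitroso group to the amine and also reduces the quinone ring, giving 5'-amino-6'-[2-(2-methoxyphenyl)ethyl]-3,3'-dimethyl-6-(2-phenylethyl)-[1,1'-biphenyl]-2,2',4,4',5-pentol F3. Oxidation with FeCl3 in dilute aqueous HCl turns the aminoresorcinol ring into the hydroxyquinone through hydrolysis of its quinone imine and re-oxidises ring A, giving 15.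

Step 7 (first Teuber oxidation). The risks are over-oxidation and loss of the sensitive hydroxyquinone on work-up. The fallback sets out from compound 8 and comes back at compound 9. Vilsmeier–Haack formylation (POCl3, DMF, MeCN, 0 °C, then aqueous NaOAc) at the only free activated position gives 2,4-dihydroxy-3-methyl-6-(2-phenylethyl)benzaldehyde F4. Dakin oxidation (H2O2, aqueous NaOH, 0 °C, under N2, acidic work-up) replaces the formyl group by hydroxyl to give 3-methyl-6-(2-phenylethyl)benzene-1,2,4-triol F5. Mild oxidation with Ag2O in Et2O (or air) then gives 9.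

**Further compounds**
F1 | step 10 | 2-bromo-5-hydroxy-6-methyl-3-(2-phenylethyl)cyclohexa-2,5-diene-1,4-dione | CC1=C(O)C(=O)C(CCc2ccccc2)=C(Br)C1=O
F2 | step 11 | 2-{2,4-dihydroxy-6-[2-(2-methoxyphenyl)ethyl]-3-methyl-5-nitrosophenyl}-5-hydroxy-6-methyl-3-(2-phenylethyl)cyclohexa-2,5-diene-1,4-dione | CC1=C(O)C(=O)C(CCc2ccccc2)=C(c2c(O)c(C)c(O)c(N=O)c2CCc2ccccc2OC)C1=O
F3 | step 11 | 5'-amino-6'-[2-(2-methoxyphenyl)ethyl]-3,3'-dimethyl-6-(2-phenylethyl)-[1,1'-biphenyl]-2,2',4,4',5-pentol | Cc1c(O)c(O)c(CCc2ccccc2)c(-c2c(O)c(C)c(O)c(N)c2CCc2ccccc2OC)c1O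
F4 | step 7 | 2,4-dihydroxy-3-methyl-6-(2-phenylethyl)benzaldehyde | Cc1c(O)cc(CCc2ccccc2)c(C=O)c1O
F5 | step 7 | 3-methyl-6-(2-phenylethyl)benzene-1,2,4-triol | Cc1c(O)cc(CCc2ccccc2)c(O)c1O
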